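# Proposed total synthesis of 3,4,5-tribromo-2-(3,5-dibromo-2-methoxyphenoxy)phenol (CNP0295171.0)

## Structural features

The target consists of two benzene rings, ring A and ring B, joined by a single ether oxygen; it has no stereocentre, so the problem is one of regiochemistry. Ring A carries the methoxy group at C1, bromine at C2 and C4, hydrogen at C3 and C5, and the ether oxygen at C6. Ring B carries a free hydroxyl next to its ether carbon, one hydrogen next to that hydroxyl, and three contiguous bromines on the remaining carbons. Both ether carbons are flanked by ortho substituents (methoxy on ring A, hydroxyl and bromine on ring B), so a direct aryl–oxygen coupling would have to join two hindered partners in the presence of C–Br bonds that copper or palladium catalysts attack. The fragile groups are the five aryl bromides, which exclude halogen-exchanging organolithium bases, hydrogenolysis and cross-coupling, and the free phenol, which excess bromine can over-oxidise. The real difficulty is to place five bromines without ambiguity and to methylate one of two catechol-type oxygens while the other stays free. The key step exploits the fact that C1 of ring A bears oxygen directly beside the ether carbon C6 while C5 is unsubstituted. C1 to C4 with the C1 oxygen then correspond to C3 to C6 of 3-hydroxy-2-pyrone, and C6–C5 to a two-carbon alkene that already carries the ring B aryloxy group, so ring A can be built onto the ether oxygen and need not be coupled to it.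

## Logic of the disconnections

**16 to 15.** The O–isopropyl bond on the ring B oxygen is cut. The two phenolic oxygens of the target differ only in that one is methylated, so the ring B oxygen must travel through the route under a group that can be removed beside a methyl ether. The gain is that 15 has no acidic site and holds all five bromines. The forward dealkylation must tell a secondary from a primary alkyl ether and leave C–Br alone, which points to a boron Lewis acid at low temperature.

**15 to 14.** The O–CH3 bond on ring A is cut. A free hydroxyl at C1 is needed one stage earlier as the directing group for bromination. The gain is small in atoms but decisive for regiocontrol. The forward step is the alkylation of a hindered but acidic phenol, and nothing else in 14 can be alkylated.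

**14 to 13.** The C2–Br and C4–Br bonds of ring A are cut. Both lie ortho and para to the C1 hydroxyl, the strongest donor in the molecule. Ring A is reduced to a ring with only its two oxygens, which is what a cycloaddition can deliver. The forward step requires the hydroxyl to outrank the aryloxy group at C6, ring B with its single hydrogen to stay untouched, and the isopropyl ether to survive the acid that is set free.

**13 to 9 and 10.** The C1–C6 and C4–C5 bonds of ring A are cut, after formal return of CO2 across C1/C4 and of sulfinic acid across C5–C6. This removes ring A while the ether oxygen stays on ring B, so no aryl–oxygen bond between two hindered, brominated arenes has to be made. The gain is the largest of the route: 13 falls into the commercial 10 and into 9, which holds all of ring B. The forward step demands that C6 of 10 bonds to the CH2 terminus of 9, that the alkene of 9 stays electrophilic despite its oxygen substituent, and that the adduct loses CO2 and sulfinate cleanly.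

**9 to 5 and 6.** The C=CH2 bond is cut. The methylene carbon is added as a one-carbon electrophile to the sulfonyl-stabilised carbanion, and loss of water sets the alkene. The gain is that 5 needs no carbon–carbon bond formation at all. The forward step needs an amide base that deprotonates alpha to sulfur without exchanging aryl bromine, and a mild dehydration.

**5 to 4.** The two S=O bonds are cut. A halomethyl sulfone is inert to SN2, and the route through an aryl chloromethyl ether and a sulfinate passes a volatile alkylating agent that also tends to capture a second phenoxide. At the sulfide level the electrophile is activated and the later oxidation is routine. The gain is reliability and safer handling at no cost in steps. The oxidant must spare the aryl ether and the bromides.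

**4 to 2 and 3.** The O–CH2 bond is cut. This joins ring B to the future C6 of ring A through the oxygen that becomes the diaryl ether oxygen. The forward step needs a reactive SN2 partner for a hindered, weakly basic phenoxide, which 3 provides.

**2 to 1.** The three C–Br bonds of ring B are cut. They sit ortho and para to the free hydroxyl and para to the isopropoxy group, so the oxygen that directs here is the one that later becomes the ether oxygen, and the oxygen that must end free is the one masked. The gain is a commercial catechol mono-ether. The forward step must leave the fourth position, which is ortho only to the bulky ether, so stoichiometry and buffering matter.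

## Other disconnections considered

**Alternative 1:** The cut is at C1–C2 and C2–C3 of ring A, the excised carbon C2 carrying its bromine.
- **Forward step:** the silyl enol ether A3 of the cyclopentanone A2, formed on the side away from the aryloxy carbon, takes up the dihalocarbene generated from bromoform A4 and a tert-butoxide base. The dibromocyclopropane opens with loss of bromide to the racemic 2-bromoenone A1.
- **In favour:** this ring expansion of cyclic silyl enol ethers is a well-established reaction type. It places the C2 bromine by construction, not by a directing effect, and on that point it is better than the chosen plan. Like the chosen plan it makes the ether linkage by simple O-alkylation of 2 (here with a 2-halocyclopentanone), so the two are equal in avoiding an aryl–oxygen coupling.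
- **Against:** A1 lies two hydrogens above the phenol level. The dehydrogenation has to be done without palladium because of the aryl bromides, on an enone whose alpha-prime carbon bears the aryloxy group. Enolisation of A2 must go away from the oxygenated alpha carbon, which is the more acidic one, so the regiochemistry of A3 is not assured. C4 bromination, methylation and deprotection are still required.
- **Comparison:** counting from 1, the sequence (2, A2, A3, A1, aromatisation, C4 bromination, methylation, deprotection) has the same eight steps as the chosen route. It trades a secure cycloaddition regiochemistry and a directly aromatic product for an oxidation-state adjustment and an enolisation problem.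

**Alternative 2:** The cut is at C2–C3 and C5–C6, dividing ring A into the three carbons C6–C1–C2 of the aryloxyacetone A6 and the three carbons C3–C4–C5 of 2-bromomalonaldehyde A7.
- **Forward step:** under amine base both alpha carbons of A6 condense with the two formyl groups of A7, and the second, intramolecular aldol condensation closes ring A as the phenol A5, which already holds the C4 bromine.
- **In favour:** A6 should come from 2 and a haloacetone in one step. After A5 only one position ortho to the hydroxyl is open and the para position is blocked, so the last ring A bromination is unambiguous. On both counts, step economy (six steps from 1 against eight) and certainty of the final bromination, this alternative is better than the chosen plan. It is equal in building ring A on the preformed ether oxygen.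
- **Against:** double condensation of a ketone with a 2-substituted malonaldehyde is secure mainly for strongly acceptor-substituted congeners. In A7 the halogen sits on the carbon between two carbonyls, so alkylation of the enolate, furan formation of the Feist–Benary type and base-induced decomposition of A7 compete with the desired carbonyl condensations.
- **Comparison:** the pyrone route is longer, but each of its stages (amine-catalysed cycloaddition, loss of CO2, loss of sulfinate) has a close analogy, whereas the benzannulation to A5 rests on a chemoselectivity that cannot be predicted with confidence.

**Alternative 3:** The cut is at C5–C6 and C1–C6, so that the single carbon C6 with its aryloxy group is inserted between the ends of a five-carbon chain.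
- **Forward step:** the ylide A10 adds to the ring carbon next to oxygen and remote from the methoxy group of the pyrylium salt A9 (from the pyranone A11 and a hard methylating agent). The 2H-pyran opens to a dienoate, and the regenerated ylide closes ring A by intramolecular Wittig reaction on the ester carbonyl, giving A8, which is identical with 15.
- **In favour:** the methoxy group and both ring A bromines arrive in place, so no late bromination or methylation is needed and only the deprotection follows. In convergence, in the certainty of the ring A substitution pattern and in step count (about six steps from 1) this alternative is better than the chosen plan.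
- **Against:** several untested demands are stacked in one operation. The ylide must attack one of three electrophilic ring positions of A9, A10 must be generated with base beside a highly electrophilic and moisture-sensitive cation, and the Wittig reaction must occur on an ester carbonyl. The phosphonium precursor of A10 would also come from 2 through an aryl halomethyl ether, the hazardous and acetal-prone intermediate that the chosen plan avoids.
- **Comparison:** the chosen plan is longer and relies on directing effects for two bromines, but its mechanism is the more conservative.

Key step: step 5

Remark on the chemistry: the target has no stereocentre; 7, 8, 11 and 12 contain transient stereocentres that form without control and are removed later, and 6 is taken as the monomer obtained by cracking commercial paraformaldehyde.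

## Route

**Step 1**
Reactants: 1 2-isopropoxyphenol
Product: 2 2,3,4-tribromo-6-isopropoxyphenol
Conditions: Br2 (3.1 equiv), NaOAc, AcOH, 15 °C to rt
Reagents that add atoms: bromine, BrBr
Why: Electrophilic aromatic bromination; the hydroxyl directs to its ortho and para positions and the isopropoxy group to its para position, while the fourth position is ortho only to the bulky ether and meta to the hydroxyl and should be left when bromine is limited to three equivalents; acetate buffers HBr so the isopropyl ether is not cleaved.

**Step 2**
Reactants: 2 2,3,4-tribromo-6-isopropoxyphenol; 3 chloromethyl phenyl sulfide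
Product: 4 1,2,3-tribromo-5-isopropoxy-4-[(phenylsulfanyl)methoxy]benzene
Conditions: K2CO3, NaI (cat.), DMF, rt to 50 °C
Reagents that add atoms: none
Why: Williamson O-alkylation (phenylthiomethyl ether formation); the acidic phenol is fully ionised by carbonate, and the alpha-chloro sulfide, further activated by Finkelstein exchange, is reactive enough for a phenoxide with two ortho substituents.

**Step 3**
Reactants: 4 1,2,3-tribromo-5-isopropoxy-4-[(phenylsulfanyl)methoxy]benzene
Product: 5 1,2,3-tribromo-5-isopropoxy-4-[(phenylsulfonyl)methoxy]benzene
Conditions: mCPBA (2.3 equiv), CH2Cl2, 0 °C to rt
Reagents that add atoms: 3-chloroperoxybenzoic acid, OOC(=O)c1cccc(Cl)c1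
Why: Peracid oxidation of sulfide through sulfoxide to sulfone; the electron-poor polybrominated ring, the ethers and the C–Br bonds are inert to the peracid.

**Step 4**
Reactants: 5 1,2,3-tribromo-5-isopropoxy-4-[(phenylsulfonyl)methoxy]benzene; 6 formaldehyde
Product: 9 1,2,3-tribromo-5-isopropoxy-4-{[1-(phenylsulfonyl)ethenyl]oxy}benzene, via lithium alkoxide 7 (not isolated), via mesylate 8 (not isolated)
Conditions: LiN(SiMe3)2 (1.1 equiv), THF, −78 °C; CH2O (gas, from cracked paraformaldehyde), −78 °C; MsCl, −78 to 0 °C; Et3N, 0 °C to rt
Reagents that add atoms: methanesulfonyl chloride, CS(=O)(=O)Cl, and LiN(SiMe3)2, [Li+].C[Si](C)(C)[N-][Si](C)(C)C (their atoms remain only in the intermediates 8 and 7 and are absent from 9)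
Why: Hydroxymethylation of a sulfonyl-stabilised carbanion, then mesylation and E1cB elimination to the vinyl sulfone; the silylamide base removes the proton alpha to sulfur and oxygen without halogen–lithium exchange, and the remaining alpha proton of 8 is acidic enough for Et3N.

**Step 5**
Reactants: 9 1,2,3-tribromo-5-isopropoxy-4-{[1-(phenylsulfonyl)ethenyl]oxy}benzene; 10 3-hydroxy-2H-pyran-2-one
Product: 13 2-(2,3,4-tribromo-6-isopropoxyphenoxy)phenol, via bridged lactone 11 (not isolated), via cyclohexadienol 12 (not isolated)
Conditions: 10 (1.5 equiv), Et3N (2 equiv), CH2Cl2, rt; then PhMe, Et3N, 100 °C (sealed tube)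
Reagents that add atoms: none
Why: Et3N deprotonates 10 to the 3-oxido-2-pyrone, an electron-rich diene whose nucleophilic terminus C6 attacks the methylene carbon of 9 while C3 bonds to the carbon that carries the sulfonyl and aryloxy groups, giving the bridged lactone 11 by a [4+2] cycloaddition or its stepwise Michael–aldol equivalent. Heating drives a retro-[4+2] loss of CO2 from 11 to the dienol 12, which aromatises by loss of benzenesulfinate from C6, helped by the lone pair of the aryloxy oxygen and by the base, with removal of a proton from C5. The closest known reactions are the amine-catalysed Diels–Alder reactions of 3-hydroxy-2-pyrone with acrylates, maleimides and other electron-poor alkenes, the thermal decarboxylation of their adducts, and the use of vinyl sulfones as alkyne equivalents; the dienophile here differs in its additional 1-aryloxy substituent. Ring A is closed in the cycloaddition itself, both new bonds (C1–C6 and C4–C5) being made to the two-carbon unit in an intermolecular [4+2] mode, and the carbocycle is freed from the lactone bridge afterwards. No stereocentre survives, since those of 11 and 12 form as mixtures and are erased on aromatisation. The step needs ortho regiochemistry, with the sulfonyl-bearing carbon next to the hydroxylated carbon, and this is secured by the polarity match between the nucleophilic C6 of the oxidopyrone and the electrophilic methylene terminus of the vinyl sulfone. It also needs attack through carbon and not through oxygen of the oxidopyrone, which the soft conjugated acceptor and the reversibility of oxygen addition should favour.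

**Step 6**
Reactants: 13 2-(2,3,4-tribromo-6-isopropoxyphenoxy)phenol
Product: 14 2,4-dibromo-6-(2,3,4-tribromo-6-isopropoxyphenoxy)phenol
Conditions: Br2 (2.05 equiv), NaOAc, AcOH/CH2Cl2, 0 °C to rt
Reagents that add atoms: bromine, BrBr
Why: Electrophilic aromatic bromination directed by the free hydroxyl to its open para and ortho positions (C4 and C2 of ring A); the aryloxy group with its electron-poor aryl is a much weaker donor, ring B is deactivated by three bromines, and the stoichiometry stops the reaction at two bromines.

**Step 7**
Reactants: 14 2,4-dibromo-6-(2,3,4-tribromo-6-isopropoxyphenoxy)phenol
Product: 15 1,2,3-tribromo-4-(3,5-dibromo-2-methoxyphenoxy)-5-isopropoxybenzene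
Conditions: MeI, K2CO3, DMF, rt
Reagents that add atoms: iodomethane, CI
Why: Williamson O-methylation of the only free hydroxyl; the phenol is acidic (ortho and para bromine), and the small electrophile tolerates the two ortho substituents.

**Step 8**
Reactants: 15 1,2,3-tribromo-4-(3,5-dibromo-2-methoxyphenoxy)-5-isopropoxybenzene
Product: 16 3,4,5-tribromo-2-(3,5-dibromo-2-methoxyphenoxy)phenol
Conditions: BCl3 (2 equiv), CH2Cl2, −78 to 0 °C; then H2O
Reagents that add atoms: none
Why: Lewis acid dealkylation of an aryl isopropyl ether; after coordination of boron the secondary alkyl group departs through a cation-like transition state far more readily than the methyl group, so the ring A methyl ether and the aryl bromides should remain.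

## Compound list

1 | 2-isopropoxyphenol | CC(C)Oc1ccccc1O | starting material
2 | 2,3,4-tribromo-6-isopropoxyphenol | Oc1c(OC(C)C)cc(Br)c(Br)c1Br | intermediate
3 | chloromethyl phenyl sulfide | ClCSc1ccccc1 | starting material
4 | 1,2,3-tribromo-5-isopropoxy-4-[(phenylsulfanyl)methoxy]benzene | CC(C)Oc1cc(Br)c(Br)c(Br)c1OCSc1ccccc1 | intermediate
5 | 1,2,3-tribromo-5-isopropoxy-4-[(phenylsulfonyl)methoxy]benzene | CC(C)Oc1cc(Br)c(Br)c(Br)c1OCS(=O)(=O)c1ccccc1 | intermediate
6 | formaldehyde (monomer from cracked paraformaldehyde) | C=O | starting material
7 | lithium 2-(phenylsulfonyl)-2-(2,3,4-tribromo-6-isopropoxyphenoxy)ethan-1-olate (racemic) | [Li+].[O-]CC(Oc1c(OC(C)C)cc(Br)c(Br)c1Br)S(=O)(=O)c1ccccc1 | intermediate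
8 | 2-(phenylsulfonyl)-2-(2,3,4-tribromo-6-isopropoxyphenoxy)ethyl methanesulfonate (racemic) | CS(=O)(=O)OCC(Oc1c(OC(C)C)cc(Br)c(Br)c1Br)S(=O)(=O)c1ccccc1 | intermediate
9 | 1,2,3-tribromo-5-isopropoxy-4-{[1-(phenylsulfonyl)ethenyl]oxy}benzene | C=C(Oc1c(OC(C)C)cc(Br)c(Br)c1Br)S(=O)(=O)c1ccccc1 | intermediate
10 | 3-hydroxy-2H-pyran-2-one | O=C1OC=CC=C1O | starting material
11 | 4-hydroxy-8-(phenylsulfonyl)-8-(2,3,4-tribromo-6-isopropoxyphenoxy)-2-oxabicyclo[2.2.2]oct-5-en-3-one (racemic, endo/exo mixture) | O=C1OC2C=CC1(O)C(Oc3c(OC(C)C)cc(Br)c(Br)c3Br)(S(=O)(=O)c3ccccc3)C2 | intermediate
12 | 6-(phenylsulfonyl)-6-(2,3,4-tribromo-6-isopropoxyphenoxy)cyclohexa-1,3-dien-1-ol (racemic) | OC1=CC=CCC1(Oc1c(OC(C)C)cc(Br)c(Br)c1Br)S(=O)(=O)c1ccccc1 | intermediate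
13 | 2-(2,3,4-tribromo-6-isopropoxyphenoxy)phenol | Oc1ccccc1Oc1c(OC(C)C)cc(Br)c(Br)c1Br | intermediate
14 | 2,4-dibromo-6-(2,3,4-tribromo-6-isopropoxyphenoxy)phenol | Oc1c(Br)cc(Br)cc1Oc1c(OC(C)C)cc(Br)c(Br)c1Br | intermediate
15 | 1,2,3-tribromo-4-(3,5-dibromo-2-methoxyphenoxy)-5-isopropoxybenzene | COc1c(Br)cc(Br)cc1Oc1c(OC(C)C)cc(Br)c(Br)c1Br | intermediate
16 | 3,4,5-tribromo-2-(3,5-dibromo-2-methoxyphenoxy)phenol | COc1c(Br)cc(Br)cc1Oc1c(O)cc(Br)c(Br)c1Br | target

## Step count and least certain steps

Total step count: 8. Longest linear sequence: 8 steps, from 1 to 16; 3, 6 and 10 are commercial and enter directly.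

**Step 5 (key step).** The 1-aryloxy substituent may lower the electrophilicity of the alkene so far that reversible oxygen addition of the oxidopyrone, or slow decomposition of 10 under base, outruns carbon–carbon bond formation. Incomplete loss of CO2 or sulfinate on heating is the second risk.
- Fallback: this gives up ring construction and makes the aryl–oxygen bond directly. It sets out from 2 and returns at 13.
- Aromatic nucleophilic substitution of the phenoxide of 2 on 2-fluorobenzaldehyde (K2CO3, DMF, 100 °C) should give 2-(2,3,4-tribromo-6-isopropoxyphenoxy)benzaldehyde F1.
- Baeyer–Villiger oxidation with mCPBA in CH2Cl2 should convert F1 into 2-(2,3,4-tribromo-6-isopropoxyphenoxy)phenyl formate F2, and NaOH in aqueous MeOH should hydrolyse F2 to 13.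
- Its weak points are the low nucleophilicity of the hindered phenoxide and the migratory preference in the oxidation.

**Step 4.** The lithiated alpha-aryloxy sulfone may decay before it is trapped, by expulsion of the electron-poor aryloxide from the carbanion carbon or by attack on a ring bromine. The alkoxide 7 may lose formaldehyde again or take up a second equivalent.
- Fallback: this avoids carbanions altogether. It sets out from 2 and returns at 9.
- Chlorine addition to phenyl vinyl sulfide with SO2Cl2 should give [(1,2-dichloroethyl)sulfanyl]benzene F3.
- The phenoxide of 2 (K2CO3, MeCN) should displace the sulfur-activated alpha chloride of F3 to give 1,2,3-tribromo-4-[2-chloro-1-(phenylsulfanyl)ethoxy]-5-isopropoxybenzene F4.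
- mCPBA should oxidise F4 to 1,2,3-tribromo-4-[2-chloro-1-(phenylsulfonyl)ethoxy]-5-isopropoxybenzene F5, and Et3N should eliminate HCl from F5 to 9.

**Step 1.** The third bromine may be misdirected to the position ortho to the isopropoxy group, a fourth bromine may enter, or HBr may cleave the ether if buffering is insufficient.
- Fallback: two bromines are fixed by symmetry and only one is left to the hydroxyl. It does not start from 1; it replaces 1 by commercial 4,5-dibromobenzene-1,2-diol and returns at 2.
- Mono-alkylation with 2-bromopropane (1 equiv, K2CO3, DMF) should give 4,5-dibromo-2-isopropoxyphenol F6. Only one mono-ether is possible because the diol is symmetric.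
- Amine-mediated ortho bromination of F6 (Br2, 1 equiv, t-BuNH2, PhMe, −70 °C) should deliver bromine next to the free hydroxyl and give 2.

**Step 6.** The second bromine may be diverted to a position activated by the aryloxy group instead of the position ortho to the hydroxyl, or substitution may start at the single ring B hydrogen.
- Fallback: reagent-controlled delivery in two stages. It sets out from 13 and returns at 14.
- Bromination through the amine–phenol complex (Br2, 1 equiv, t-BuNH2, PhMe, −70 °C) should place the first bromine ortho to the hydroxyl and give 2-bromo-6-(2,3,4-tribromo-6-isopropoxyphenoxy)phenol F7.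
- A para-selective ammonium tribromide (Bu4NBr3, CH2Cl2/MeOH, rt) should then convert F7 into 14.

## Further compounds

F1 | step 5 | 2-(2,3,4-tribromo-6-isopropoxyphenoxy)benzaldehyde | O=Cc1ccccc1Oc1c(OC(C)C)cc(Br)c(Br)c1Br
F2 | step 5 | 2-(2,3,4-tribromo-6-isopropoxyphenoxy)phenyl formate | O=COc1ccccc1Oc1c(OC(C)C)cc(Br)c(Br)c1Br
F3 | step 4 | [(1,2-dichloroethyl)sulfanyl]benzene (racemic) | ClCC(Cl)Sc1ccccc1
F4 | step 4 | 1,2,3-tribromo-4-[2-chloro-1-(phenylsulfanyl)ethoxy]-5-isopropoxybenzene (racemic) | ClCC(Oc1c(OC(C)C)cc(Br)c(Br)c1Br)Sc1ccccc1
F5 | step 4 | 1,2,3-tribromo-4-[2-chloro-1-(phenylsulfonyl)ethoxy]-5-isopropoxybenzene (racemic) | ClCC(Oc1c(OC(C)C)cc(Br)c(Br)c1Br)S(=O)(=O)c1ccccc1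
F6 | step 1 | 4,5-dibromo-2-isopropoxyphenol | CC(C)Oc1cc(Br)c(Br)cc1O
F7 | step 6 | 2-bromo-6-(2,3,4-tribromo-6-isopropoxyphenoxy)phenol | Oc1c(Br)cccc1Oc1c(OC(C)C)cc(Br)c(Br)c1Br
A1 | alternative 1 | 2-bromo-6-(2,3,4-tribromo-6-isopropoxyphenoxy)cyclohex-2-en-1-one (racemic) | O=C1C(Br)=CCCC1Oc1c(OC(C)C)cc(Br)c(Br)c1Br
A2 | alternative 1 | 2-(2,3,4-tribromo-6-isopropoxyphenoxy)cyclopentan-1-one (racemic) | O=C1CCCC1Oc1c(OC(C)C)cc(Br)c(Br)c1Br
A3 | alternative 1 | trimethyl{[5-(2,3,4-tribromo-6-isopropoxyphenoxy)cyclopent-1-en-1-yl]oxy}silane (racemic) | C[Si](C)(C)OC1=CCCC1Oc1c(OC(C)C)cc(Br)c(Br)c1Br
A4 | alternative 1 | bromoform | BrC(Br)Br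
A5 | alternative 2 | 4-bromo-2-(2,3,4-tribromo-6-isopropoxyphenoxy)phenol | Oc1ccc(Br)cc1Oc1c(OC(C)C)cc(Br)c(Br)c1Br
A6 | alternative 2 | 1-(2,3,4-tribromo-6-isopropoxyphenoxy)propan-2-one | CC(=O)COc1c(OC(C)C)cc(Br)c(Br)c1Br
A7 | alternative 2 | 2-bromopropanedial (2-bromomalonaldehyde) | O=CC(Br)C=O
A8 | alternative 3 | 1,2,3-tribromo-4-(3,5-dibromo-2-methoxyphenoxy)-5-isopropoxybenzene | COc1c(Br)cc(Br)cc1Oc1c(OC(C)C)cc(Br)c(Br)c1Br
A9 | alternative 3 | 3,5-dibromo-2-methoxypyrylium tetrafluoroborate | COc1[o+]cc(Br)cc1Br.F[B-](F)(F)F
A10 | alternative 3 | triphenyl[(2,3,4-tribromo-6-isopropoxyphenoxy)methylidene]-lambda5-phosphane | CC(C)Oc1cc(Br)c(Br)c(Br)c1OC=P(c1ccccc1)(c1ccccc1)c1ccccc1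
A11 | alternative 3 | 3,5-dibromo-2H-pyran-2-one | O=C1OC=C(Br)C=C1Br
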